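The ten-membered carbocycle is closed at C9–C10 by an intramolecular Mukaiyama aldol addition. The C8 silyl enol ether adds through C9 to the C10 methyl ketone, forming the ring and the tertiary carbinol in one operation and leaving a C8 ketone for the ester-bearing carbinol. The precursor is a cis-4,5-disubstituted α-methylene-γ-butyrolactone whose C6/C7 stereocentres come from natural (2R,3S)-isocitric acid; it carries the enol silane on C7 and a (Z)-configured enone chain (C5 to C1, C10) on C6. The step exploits the 1,3-dioxygenation O8/O10 flanking C9 and the turn imposed by the cis-fused lactone ring and the Z-C4=C5 bond.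

Key step: step 10

Remark: atoms carry germacranolide numbers (ring C1–C10, lactone C11/C12, exo-methylene C13, methyl C14 on C10, methyl C15 on C4); read from its SMILES the target is the (1E,4Z,6S,7R,8R,10R,2′S) isomer with a cis-fused lactone (H6 and H7 on the same face), and this isomer is the one made.

Step 1
Reactants: 1 potassium hydrogen (1R,2S)-1-hydroxypropane-1,2,3-tricarboxylate (natural (2R,3S)-isocitrate, monopotassium salt)
Product: 3 (3aS,6aR)-3a,6a-dihydrofuro[3,4-b]furan-2,4,6(3H)-trione (cis-fused lactone anhydride; C5 and C8 are the anhydride carbonyls), via isocitric acid lactone 2 (not isolated)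
Conditions: aq. HCl, evaporate, 100 °C; then Ac2O, 60 °C
Reagents that add atoms: none
Why: Acid-promoted γ-lactonisation of the C6 hydroxyl onto C12 and dehydration of the cis-1,2-dicarboxylic acid to the five-membered cyclic anhydride; C6 and C7 come unchanged from the chiral pool, and their cis relationship is what allows the bicyclic anhydride to form.

Step 2
Reactants: 3 (3aS,6aR)-3a,6a-dihydrofuro[3,4-b]furan-2,4,6(3H)-trione
Product: 4 (3aS,6aR)-6-hydroxytetrahydrofuro[3,4-b]furan-2,4-dione (lactol at C5, both anomers; ring tautomer of the C5 aldehyde / C8 acid)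
Conditions: LiAlH(OtBu)3 (1.05 equiv), THF, −78 → −40 °C; aq. HCl work-up
Reagents that add atoms: none
Why: Partial hydride reduction of a cyclic anhydride to a lactol; the hindered monohydride should add to the more electrophilic carbonyl C5 (next to the oxygen-bearing C6) and stop at the aluminated hemiacylal, leaving the γ-lactone and the C8 carboxyl untouched.

Step 3
Reactants: 4 (3aS,6aR)-6-hydroxytetrahydrofuro[3,4-b]furan-2,4-dione
Product: 5 (2R,3S)-2-[(1Z)-2-iodoprop-1-en-1-yl]-5-oxooxolane-3-carboxylic acid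
Conditions: EtPPh3I, n-BuLi, THF, 0 °C; I2, −78 °C; NaN(SiMe3)2, −20 °C; then 4 (pre-treated with NaN(SiMe3)2), −78 → −20 °C; aq. HCl
Reagents that add atoms: ethyltriphenylphosphonium iodide CC[P+](c1ccccc1)(c1ccccc1)c1ccccc1.[I-]; iodine II
Why: Stork–Zhao olefination of the aldehyde tautomer of the lactol (opened as its carboxylate) with the α-iodo ylide should give the (Z)-iodoalkene (iodine cis to C6) under kinetic control and frees the C8 carboxylic acid.

Step 4
Reactants: 5 (2R,3S)-2-[(1Z)-2-iodoprop-1-en-1-yl]-5-oxooxolane-3-carboxylic acid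
Product: 7 (4S,5R)-4-acetyl-5-[(1Z)-2-iodoprop-1-en-1-yl]oxolan-2-one, via acid chloride 6 (not isolated)
Conditions: 1-chloro-N,N,2-trimethylprop-1-en-1-amine, CH2Cl2, 0 °C; then Me2CuLi, Et2O, −78 °C
Reagents that add atoms: lithium dimethylcuprate [Li+].C[Cu-]C
Why: Neutral acid chloride formation followed by acylation of the diorganocuprate (ketone synthesis from an acid chloride) should stop at the methyl ketone and, at −78 °C, leave the lactone and the alkenyl iodide alone; no base is present, so C7 is not epimerised.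

Step 5
Reactants: 7 (4S,5R)-4-acetyl-5-[(1Z)-2-iodoprop-1-en-1-yl]oxolan-2-one
Product: 8 (4S,5R)-4-[1-(tert-butyldimethylsilyloxy)ethenyl]-5-[(1Z)-2-iodoprop-1-en-1-yl]oxolan-2-one
Conditions: LiN(SiMe3)2 (1.05 equiv), THF, −78 °C; then TBSOTf
Reagents that add atoms: tert-butyldimethylsilyl trifluoromethanesulfonate CC(C)(C)[Si](C)(C)OS(=O)(=O)C(F)(F)F
Why: Kinetic enolisation on the methyl side (C9) and O-silylation give the regiodefined silyl enol ether, which also removes the ketone that could trap the alkenylchromium species of step 6 and masks the acidity of H7.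

Step 6
Reactants: 8 (4S,5R)-4-[1-(tert-butyldimethylsilyloxy)ethenyl]-5-[(1Z)-2-iodoprop-1-en-1-yl]oxolan-2-one; 9 acrolein (prop-2-enal)
Product: 10 (4S,5S)-4-[1-(tert-butyldimethylsilyloxy)ethenyl]-5-[(1Z,3S)-3-hydroxy-2-methylpenta-1,4-dien-1-yl]oxolan-2-one
Conditions: CrCl2, NiCl2 (cat.), chiral oxazoline–sulfonamide ligand (enantiomer giving 3S), Et3N, THF, rt
Reagents that add atoms: none
Why: Nozaki–Hiyama–Kishi coupling of the alkenyl iodide with the aldehyde is chemoselective beside lactone and enol silane and retains the Z geometry; the C3 carbinol is set S by the chiral ligand on chromium (ligand control), this being the epimer whose silyloxy group should point outward in the ring-closing conformer of step 10.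

Step 7
Reactants: 10 (4S,5S)-4-[1-(tert-butyldimethylsilyloxy)ethenyl]-5-[(1Z,3S)-3-hydroxy-2-methylpenta-1,4-dien-1-yl]oxolan-2-one
Product: 11 (4S,5S)-4-[1-(tert-butyldimethylsilyloxy)ethenyl]-5-[(1Z,3S)-3-(tert-butyldimethylsilyloxy)-2-methylpenta-1,4-dien-1-yl]oxolan-2-one
Conditions: TBSOTf, 2,6-lutidine, CH2Cl2, −78 °C
Reagents that add atoms: tert-butyldimethylsilyl trifluoromethanesulfonate CC(C)(C)[Si](C)(C)OS(=O)(=O)C(F)(F)F
Why: Silylation of the secondary allylic alcohol under non-acidic conditions keeps C3 at the alcohol oxidation level, so that no ene-dione is present during ring closure.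

Step 8
Reactants: 11 (4S,5S)-4-[1-(tert-butyldimethylsilyloxy)ethenyl]-5-[(1Z,3S)-3-(tert-butyldimethylsilyloxy)-2-methylpenta-1,4-dien-1-yl]oxolan-2-one
Product: 14 (4S,5S)-3-methylidene-4-[1-(tert-butyldimethylsilyloxy)ethenyl]-5-[(1Z,3S)-3-(tert-butyldimethylsilyloxy)-2-methylpenta-1,4-dien-1-yl]oxolan-2-one, via Mannich base 12 (not isolated), via methiodide 13 (not isolated)
Conditions: LiN(iPr)2, THF, −78 °C; CH2=NMe2+ I−, −78 → −40 °C; then MeI, CH2Cl2, rt; aq. NaHCO3
Reagents that add atoms: dimethyl(methylidene)ammonium iodide C=[N+](C)C.[I-]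
Why: α-Methylenation of the lactone through its lithium enolate (the only acidic site now that C8 is an enol ether) by Mannich reaction, quaternisation and E1cB loss of trimethylamine; the transient C11 centre disappears, and no strong base is needed later when the C8 hydroxyl could translactonise.

Step 9
Reactants: 14 (4S,5S)-3-methylidene-4-[1-(tert-butyldimethylsilyloxy)ethenyl]-5-[(1Z,3S)-3-(tert-butyldimethylsilyloxy)-2-methylpenta-1,4-dien-1-yl]oxolan-2-one; 15 methyl vinyl ketone (but-3-en-2-one)
Product: 16 (4S,5S)-3-methylidene-4-[1-(tert-butyldimethylsilyloxy)ethenyl]-5-[(1Z,3S,4E)-3-(tert-butyldimethylsilyloxy)-2-methyl-6-oxohepta-1,4-dien-1-yl]oxolan-2-one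
Conditions: second-generation Hoveyda–Grubbs catalyst RuCl2(H2IMes)(=CH–C6H4–2-OiPr) (10 mol%), 15 (5 equiv), CH2Cl2, 40 °C
Reagents that add atoms: none
Why: Olefin cross-metathesis of the monosubstituted alkene with excess enone should give the (E)-enone, the trisubstituted alkene, the exo-methylene group and the 1,1-disubstituted enol silane being much poorer metathesis partners.

Step 10
Reactants: 16 (4S,5S)-3-methylidene-4-[1-(tert-butyldimethylsilyloxy)ethenyl]-5-[(1Z,3S,4E)-3-(tert-butyldimethylsilyloxy)-2-methyl-6-oxohepta-1,4-dien-1-yl]oxolan-2-one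
Product: 17 (1E,3S,4Z,6S,7S,10R)-3-(tert-butyldimethylsilyloxy)-10-hydroxy-8-oxogermacra-1,4,11(13)-trien-12,6-olide
Conditions: TiCl4 (1.1 equiv), CH2Cl2, −78 °C, slow addition of 16 (final 1 mM); aq. NaHCO3; used at once
Reagents that add atoms: none
Why: Intramolecular Mukaiyama aldol addition (closest known type: Lewis-acid-mediated medium-ring closure of a silyl enol ether onto a carbonyl group): TiCl4 activates the C10 ketone, C9 of the enol silane attacks it in an open transition state and the silyl group leaves as the chloride. The ten-membered ring closes in an exo-trig mode with the enol double bond inside the new ring (10-enolendo-exo-trig). A(1,3) strain at C3 and C6 (their C–H bonds eclipse the Z-C4=C5 bond), the cis-fused lactone and H7 eclipsing C8=C9 leave one ring-closing conformer, in which C5 lies over C8, C9 reaches C10 only from the enol face on the side of C6, and C1 has to sit gauche to C8. The new C10 centre is controlled by the orientation of the carbonyl in this array: with no chelating metal on O8, the Lewis-acid-bound oxygen should take the open position antiperiplanar to C8–C9, away from the bulky silyloxy group, and the methyl group the syn-clinal one, which corresponds to 10R. The step needs 1,2- rather than 1,4-addition and this facial selectivity; C2 is out of reach of C9 in the locked conformer (an eight-membered ring would require the disfavoured rotamers at C3 and C6), the enone is twisted out of conjugation there, and the (3S)-silyloxy group points outward.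

Step 11
Reactants: 17 (1E,3S,4Z,6S,7S,10R)-3-(tert-butyldimethylsilyloxy)-10-hydroxy-8-oxogermacra-1,4,11(13)-trien-12,6-olide
Product: 18 (1E,3S,4Z,6S,7R,8R,10R)-3-(tert-butyldimethylsilyloxy)-8,10-dihydroxygermacra-1,4,11(13)-trien-12,6-olide
Conditions: NaBH4, CeCl3·7H2O, MeOH/THF, −78 °C
Reagents that add atoms: none
Why: Luche reduction is 1,2-selective and non-basic, so neither the α-methylene lactone nor the aldol is harmed; hydride should enter C8 from the exo face because the C4=C5 bond, held across C8 by the cis-fused lactone, covers the other face, which gives 8R.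

Step 12
Reactants: 18 (1E,3S,4Z,6S,7R,8R,10R)-3-(tert-butyldimethylsilyloxy)-8,10-dihydroxygermacra-1,4,11(13)-trien-12,6-olide; 19 (S)-2-methylbutanoic acid
Product: 20 (1E,3S,4Z,6S,7R,8R,10R)-3-(tert-butyldimethylsilyloxy)-10-hydroxy-8-[(2S)-2-methylbutanoyloxy]germacra-1,4,11(13)-trien-12,6-olide
Conditions: EDC·HCl, DMAP (cat.), CH2Cl2, 0 °C → rt
Reagents that add atoms: none
Why: Steglich esterification should acylate the secondary C8 hydroxyl and not the tertiary C10 hydroxyl; the C2′ centre is brought in with the enantiopure acid and is not enolised under these conditions.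

Step 13
Reactants: 20 (1E,3S,4Z,6S,7R,8R,10R)-3-(tert-butyldimethylsilyloxy)-10-hydroxy-8-[(2S)-2-methylbutanoyloxy]germacra-1,4,11(13)-trien-12,6-olide
Product: 21 (1E,3S,4Z,6S,7R,8R,10R)-3,10-dihydroxy-8-[(2S)-2-methylbutanoyloxy]germacra-1,4,11(13)-trien-12,6-olide
Conditions: HF·pyridine, pyridine, THF, 0 °C → rt
Reagents that add atoms: none
Why: Buffered fluoride cleavage of the secondary silyl ether should spare the ester, the α-methylene lactone and the tertiary allylic alcohol.

Step 14
Reactants: 21 (1E,3S,4Z,6S,7R,8R,10R)-3,10-dihydroxy-8-[(2S)-2-methylbutanoyloxy]germacra-1,4,11(13)-trien-12,6-olide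
Product: 22 (1E,4Z,6S,7R,8R,10R)-10-hydroxy-8-[(2S)-2-methylbutanoyloxy]-3-oxogermacra-1,4,11(13)-trien-12,6-olide (target)
Conditions: MnO2 (activated, excess), CH2Cl2, rt
Reagents that add atoms: none
Why: Allylic oxidation with MnO2 should convert only the doubly allylic C3 alcohol (the tertiary C10 alcohol cannot be oxidised) into the cross-conjugated dienone, which also removes the auxiliary C3 stereocentre.

Compound list

1 | potassium hydrogen (1R,2S)-1-hydroxypropane-1,2,3-tricarboxylate (natural (2R,3S)-isocitrate, monopotassium salt) | OC(=O)C[C@H](C(=O)O)[C@@H](O)C(=O)[O-].[K+] | starting material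
2 | (2R,3S)-5-oxooxolane-2,3-dicarboxylic acid (isocitric acid lactone) | O=C1C[C@H](C(=O)O)[C@H](C(=O)O)O1 | intermediate
3 | (3aS,6aR)-3a,6a-dihydrofuro[3,4-b]furan-2,4,6(3H)-trione | O=C1C[C@H]2[C@@H](O1)C(=O)OC2=O | intermediate
4 | (3aS,6aR)-6-hydroxytetrahydrofuro[3,4-b]furan-2,4-dione (both anomers at the lactol carbon C5) | O=C1C[C@H]2[C@@H](O1)C(O)OC2=O | intermediate
5 | (2R,3S)-2-[(1Z)-2-iodoprop-1-en-1-yl]-5-oxooxolane-3-carboxylic acid | O=C1C[C@H](C(=O)O)[C@H](/C=C(/C)I)O1 | intermediate
6 | (2R,3S)-2-[(1Z)-2-iodoprop-1-en-1-yl]-5-oxooxolane-3-carbonyl chloride | O=C1C[C@H](C(=O)Cl)[C@H](/C=C(/C)I)O1 | intermediate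
7 | (4S,5R)-4-acetyl-5-[(1Z)-2-iodoprop-1-en-1-yl]oxolan-2-one | O=C1C[C@H](C(C)=O)[C@H](/C=C(/C)I)O1 | intermediate
8 | (4S,5R)-4-[1-(tert-butyldimethylsilyloxy)ethenyl]-5-[(1Z)-2-iodoprop-1-en-1-yl]oxolan-2-one | O=C1C[C@H](C(=C)O[Si](C)(C)C(C)(C)C)[C@H](/C=C(/C)I)O1 | intermediate
9 | acrolein (prop-2-enal) | C=CC=O | starting material
10 | (4S,5S)-4-[1-(tert-butyldimethylsilyloxy)ethenyl]-5-[(1Z,3S)-3-hydroxy-2-methylpenta-1,4-dien-1-yl]oxolan-2-one | O=C1C[C@H](C(=C)O[Si](C)(C)C(C)(C)C)[C@H](/C=C(/C)[C@@H](O)C=C)O1 | intermediate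
11 | (4S,5S)-4-[1-(tert-butyldimethylsilyloxy)ethenyl]-5-[(1Z,3S)-3-(tert-butyldimethylsilyloxy)-2-methylpenta-1,4-dien-1-yl]oxolan-2-one | O=C1C[C@H](C(=C)O[Si](C)(C)C(C)(C)C)[C@H](/C=C(/C)[C@@H](O[Si](C)(C)C(C)(C)C)C=C)O1 | intermediate
12 | 3-[(dimethylamino)methyl] derivative of 11 (Mannich base; lactone C3, i.e. C11, unassigned) | O=C1C(CN(C)C)[C@H](C(=C)O[Si](C)(C)C(C)(C)C)[C@H](/C=C(/C)[C@@H](O[Si](C)(C)C(C)(C)C)C=C)O1 | intermediate
13 | 3-[(trimethylammonio)methyl] derivative of 11, iodide (C11 unassigned) | O=C1C(C[N+](C)(C)C)[C@H](C(=C)O[Si](C)(C)C(C)(C)C)[C@H](/C=C(/C)[C@@H](O[Si](C)(C)C(C)(C)C)C=C)O1.[I-] | intermediate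
14 | (4S,5S)-3-methylidene-4-[1-(tert-butyldimethylsilyloxy)ethenyl]-5-[(1Z,3S)-3-(tert-butyldimethylsilyloxy)-2-methylpenta-1,4-dien-1-yl]oxolan-2-one | O=C1C(=C)[C@H](C(=C)O[Si](C)(C)C(C)(C)C)[C@H](/C=C(/C)[C@@H](O[Si](C)(C)C(C)(C)C)C=C)O1 | intermediate
15 | methyl vinyl ketone (but-3-en-2-one) | C=CC(C)=O | starting material
16 | (4S,5S)-3-methylidene-4-[1-(tert-butyldimethylsilyloxy)ethenyl]-5-[(1Z,3S,4E)-3-(tert-butyldimethylsilyloxy)-2-methyl-6-oxohepta-1,4-dien-1-yl]oxolan-2-one | O=C1C(=C)[C@H](C(=C)O[Si](C)(C)C(C)(C)C)[C@H](/C=C(/C)[C@@H](O[Si](C)(C)C(C)(C)C)/C=C/C(C)=O)O1 | intermediate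
17 | (1E,3S,4Z,6S,7S,10R)-3-(tert-butyldimethylsilyloxy)-10-hydroxy-8-oxogermacra-1,4,11(13)-trien-12,6-olide | C=C1C(=O)O[C@H]2/C=C(/C)[C@@H](O[Si](C)(C)C(C)(C)C)/C=C/[C@](C)(O)CC(=O)[C@@H]12 | intermediate
18 | (1E,3S,4Z,6S,7R,8R,10R)-3-(tert-butyldimethylsilyloxy)-8,10-dihydroxygermacra-1,4,11(13)-trien-12,6-olide | C=C1C(=O)O[C@H]2/C=C(/C)[C@@H](O[Si](C)(C)C(C)(C)C)/C=C/[C@](C)(O)C[C@@H](O)[C@@H]12 | intermediate
19 | (S)-2-methylbutanoic acid | CC[C@H](C)C(=O)O | starting material
20 | (1E,3S,4Z,6S,7R,8R,10R)-3-(tert-butyldimethylsilyloxy)-10-hydroxy-8-[(2S)-2-methylbutanoyloxy]germacra-1,4,11(13)-trien-12,6-olide | C=C1C(=O)O[C@H]2/C=C(/C)[C@@H](O[Si](C)(C)C(C)(C)C)/C=C/[C@](C)(O)C[C@@H](OC(=O)[C@@H](C)CC)[C@@H]12 | intermediate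
21 | (1E,3S,4Z,6S,7R,8R,10R)-3,10-dihydroxy-8-[(2S)-2-methylbutanoyloxy]germacra-1,4,11(13)-trien-12,6-olide | C=C1C(=O)O[C@H]2/C=C(/C)[C@@H](O)/C=C/[C@](C)(O)C[C@@H](OC(=O)[C@@H](C)CC)[C@@H]12 | intermediate
22 | (1E,4Z,6S,7R,8R,10R)-10-hydroxy-8-[(2S)-2-methylbutanoyloxy]-3-oxogermacra-1,4,11(13)-trien-12,6-olide | C=C1C(=O)O[C@H]2/C=C(/C)C(=O)/C=C/[C@](C)(O)C[C@@H](OC(=O)[C@@H](C)CC)[C@@H]12 | target

Total step count: 14. Longest linear sequence: 14 steps (1 → 22).

Steps most likely to fail

Step 10 (key step). The Lewis acid may divert the enol silane into 1,4-addition at C2 (closing an eight-membered ring) or ionise the doubly allylic C3–O bond before the ring closes, and the open transition state may discriminate the two faces of the C10 carbonyl less well than the conformational model predicts. The fallback sets out from 16 and removes the conjugated acceptor. Conjugate addition of benzeneselenol (PhSeH, cat. Et3N, CH2Cl2, 0 °C) to both Michael acceptors should give the bis(phenylselanyl) adduct of 16 F1, in which the acceptor is a saturated methyl ketone and the C3 silyl ether is no longer flanked by an enone. The same TiCl4-mediated closure of the C9–C10 bond would then give the bis(phenylselanyl) macrocycle F2. Oxidation (H2O2, THF/H2O, 0 °C → rt) and syn-elimination of both selenoxides, away from the oxygen-bearing C3 and towards C11–H, should restore the (E)-C1=C2 bond and the exo-methylene group; the route is rejoined at 17. This fallback does not change the facial bias, which rests on the same locked conformer.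

Step 2. Hydride may over-reduce past the lactol stage or attack the other anhydride carbonyl (C8). The fallback sets out from 3 and separates ring opening from reduction. Ethanethiol (EtSH, Et3N, CH2Cl2, 0 °C) should open the anhydride at the same, more electrophilic carbonyl to give (2R,3S)-2-[(ethylsulfanyl)carbonyl]-5-oxooxolane-3-carboxylic acid F3. Fukuyama reduction (Et3SiH, Pd/C, acetone, rt) then converts only the thioester into the aldehyde, which closes onto the neighbouring carboxylic acid; the route is rejoined at 4.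

Step 11. Hydride may be delivered to the endo face of the C8 carbonyl (poor facial selectivity), which would give the 8S alcohol. The fallback sets out from 17 and uses that alcohol instead of discarding it. The same reduction would then give the 8-epimer of 18 F4. Mitsunobu esterification of F4 with 19 (PPh3, DIAD, toluene, 0 °C) forms the C8–O bond with inversion, leaves the tertiary C10 hydroxyl untouched and should give 20 directly; the route is rejoined at 20 and step 12 is not needed.

Further compounds

F1 | step 10 | bis(phenylselanyl) adduct of 16 (PhSe on C2 and on C13; C2 and C11 unassigned, other centres as in 16) | O=C1C(C[Se]c2ccccc2)[C@H](C(=C)O[Si](C)(C)C(C)(C)C)[C@H](/C=C(/C)[C@@H](O[Si](C)(C)C(C)(C)C)C([Se]c2ccccc2)CC(C)=O)O1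
F2 | step 10 | 2,13-bis(phenylselanyl)-1,2,11,13-tetrahydro derivative of 17 (C2 and C11 unassigned, other centres as in 17) | [Se](c1ccccc1)CC1C(=O)O[C@H]2/C=C(/C)[C@@H](O[Si](C)(C)C(C)(C)C)C([Se]c3ccccc3)C[C@](C)(O)CC(=O)[C@@H]12
F3 | step 2 | (2R,3S)-2-[(ethylsulfanyl)carbonyl]-5-oxooxolane-3-carboxylic acid | O=C1C[C@H](C(=O)O)[C@H](C(=O)SCC)O1
F4 | step 11 | (1E,3S,4Z,6S,7R,8S,10R)-3-(tert-butyldimethylsilyloxy)-8,10-dihydroxygermacra-1,4,11(13)-trien-12,6-olide (8-epimer of 18) | C=C1C(=O)O[C@H]2/C=C(/C)[C@@H](O[Si](C)(C)C(C)(C)C)/C=C/[C@](C)(O)C[C@H](O)[C@@H]12
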